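Start from the slowness of one step, the loss of substrate, and let the fast steps behind it follow.

| flask | substrate | first nucleophile | second nucleophile | temperature | time | remark |
|---|---|---|---|---|---|---|
| ochre | 0.24 M (fed, over 5.0 d) | 0.120 M | 0.144 M | 25 °C | 6.0 d | all else is in the flask from the start; the feed brings no volume worth counting |
| grey | 0.24 M (in portions, 3, over 5.0 d) | 0.120 M | 0.144 M | 25 °C | 6.0 d | first portion at the start, last at 5.0 d |
| blue | 0.24 M (fed, over 5.0 d) | 0.120 M | 0.144 M |  | 6.0 d | the addition at 5 °C, then warmed to 25 °C; the feed brings no volume worth counting |
| teal | 0.24 M | 0.120 M | 0.144 M (fed, over 12 h) | 25 °C | 6.0 d | all else is in the flask from the start; the feed brings no volume worth counting |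
| violet | 0.24 M | 0.120 M | 0.144 M | 25 °C | 6.0 d | everything together at the start |
| red | 0.24 M | 0.120 M | 0.144 M |  | 6.0 d | everything together at the start at 5 °C, warmed to 25 °C at 5.0 d |

    substrate → intermediate (k1 = 8.21 × 10⁻⁴ /min, Ea1 = 95.0 kJ/mol)
    first nucleophile + intermediate → target (k2 = 1.92 /M/min, Ea2 = 51.0 kJ/mol)
    second nucleophile + intermediate → other capture product (k3 = 2.95 /M/min, Ea3 = 51.0 kJ/mol)
    intermediate → solvolysis product (k4 = 0.101 /min, Ea4 = 87.0 kJ/mol)
    crystals ⇌ target, rate k5*(cs5 - [target]) while solid is left; crystals form when [target] > cs5 (cs5 = 7.5 mM, k5 = 0.126 /min)
    (constants at 25 °C)

- what is said of target includes crystals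
- crystals is a solid; its amount is given per volume of the solution
- constants are those at 25 °C; use the activation energies for any other temperature

- the flask that comes out highest in amount of target, in percent of the substrate charged, or "all alike" when all lie within 1.5 percentage points (ochre / grey / blue / teal / violet / red / all alike)
- target at the end, in percent of the substrate charged, ochre
- target at the end, in percent of the substrate charged, grey
- target at the end, in percent of the substrate charged, blue
- target at the end, in percent of the substrate charged, teal
- target at the end, in percent of the substrate charged, violet
- target at the end, in percent of the substrate charged, red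

Reckon by hand first. Substrate has a half-life of 0.586 d. Freeze the nucleophiles at their charges and compare the exits of the intermediate:

capture by first nucleophile: 0.230 /min
capture by second nucleophile: 0.425 /min
solvolysis: 0.101 /min
first exit over the sum of the exits: 30.5%

Call this the capture share: the part of each intermediate formed that ends as target, a selectivity among the exits. It can be used because the intermediate's half-life, 0.917 min, is far shorter than the substrate's, so the intermediate chooses as soon as it forms. Crystals count as target, so they leave the share alone.

Read the outcome off it. Violet runs 10.2 half-lives, so expect target near 30.5%. In ochre, the feed balances loss until it stops, and the last day then shrinks what stands: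

substrate left: 5.19%
target: 28.9%

Now test the freeze. At this share the second nucleophile is asked for 0.135 M of its 0.144 M, so its concentration will fall well below the charge and the freeze is rough. Teal opens without the second nucleophile, at a share of 69.5%, higher than 30.5%, so put teal above violet, by an amount I do not reckon. Leave blue and red unreckoned, since their constants would first have to be moved to the cold.

The forecast names teal and gives ochre 29.8%, grey 28.1%, blue 23.9%, teal 33.4%, violet 31.4% and red 25.9%, on the ground that “the yield depends on how the short-lived intermediate partitions among the two nucleophiles and solvent”. Its violet stands above my 30.5%, and its ochre above my 28.9%.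

The simulation gives teal as highest, with ochre 29.8%, grey 28.1%, blue 23.9%, teal 33.3%, violet 31.4% and red 25.9%. The forecast holds on every count.

Violet's 31.4% stands above the capture share of 30.5%. In teal at 0.586 d, the intermediate has half-lives of 0.039 h by second nucleophile, 0.085 h by first nucleophile and 0.11 h by solvolysis, each far shorter than the 0.59 d of substrate by its own step.

Carry the share to the neighbour of teal charged with 0.41 M of substrate. There 30.5% asks for 0.125 M of target, more than the 0.120 M of first nucleophile charged, so that charge holds target to 29.3% of the substrate. The neighbour gives 27.7% of target, with 5.19% of the first nucleophile's charge left.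

The numbers belong to no real substance; the rest is arithmetic.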